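**Plan** (labdane numbering throughout)

- The target is methyl (13E)-15-acetoxylabda-8,13-dien-19-oate, (4S,5R,10S). The retrosynthesis cuts the O-acetyl group and C13=C14 (back to a C13 methyl ketone), then C4–C5 and C9–C10 of the decalin in one operation, then C1–C2 of the open chain.
- The enabling feature is quaternary C4 (C18 methyl plus C19 carboxyl) next to the ring-fusion C5–H, quaternary C10–CH3 and the ring B olefin at C8. Rings A and B therefore unfold to an E,E-diene (C5=C10, C8=C9) carrying an α-methyl β-keto ester (C3=O, C4, C19).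
- Forward: geranylacetone ketal is oxidised and brominated at its terminal E-methyl; C1–C2 is joined by alkylating the dianion of 8-phenylmenthyl 2-methylacetoacetate; a Mn(OAc)3/Cu(OAc)2 radical cascade closes ring A, then ring B, and ends as a C8 olefin.
- Stereochemistry: chair–chair folding of the E,E-diene gives the trans fusion and the axial C19 ester; the 8-phenylmenthyl ester sets the absolute sense; C9 is formed and later erased when the olefin moves to C8=C9; 13E comes from the Horner–Wadsworth–Emmons step.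
- Endgame: C3 deoxygenation, exchange of the auxiliary for the methyl ester, acid shift of the olefin, olefination, i-Bu2AlH reduction and acetylation.

Key step: step 6

Assumption: the tertiary C4 radical of the (1R,2S,5R)-8-phenylmenthyl ester is taken to cyclise from the rotamer with the ester C=O s-cis to C3 and the C3=O turned away from the ester, the aryl ring lying over the Si face of C4, so that C5 adds to the Re face and the (4S,5R,10S) series results.

**Step 1**
Reactants: 1 (E)-geranylacetone
Product: 2 2-[(3E)-4,8-dimethylnona-3,7-dien-1-yl]-2-methyl-1,3-dioxolane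
Conditions: ethylene glycol (3 equiv), PPTS (cat.), benzene, reflux, Dean–Stark
Reagents that add atoms: ethylene glycol, OCCO
Why: Acid-catalysed ketalisation driven by azeotropic removal of water masks the C13 ketone for the carbanion and hydride steps ahead, PPTS being too weak an acid to protonate the trisubstituted olefins.

**Step 2**
Reactants: 2 2-[(3E)-4,8-dimethylnona-3,7-dien-1-yl]-2-methyl-1,3-dioxolane
Product: 3 (2E,6E)-2,6-dimethyl-9-(2-methyl-1,3-dioxolan-2-yl)nona-2,6-dien-1-ol
Conditions: SeO2 (0.3 equiv), t-BuOOH (2 equiv), CH2Cl2, 0 °C to rt, stopped at partial conversion, 2 recovered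
Reagents that add atoms: selenium dioxide, O=[Se]=O (carries the oxygen); tert-butyl hydroperoxide, CC(C)(C)OO (terminal oxygen source)
Why: The Riley allylic oxidation (ene reaction, then [2,3]-sigmatropic shift) should take place at the more accessible terminal isopropylidene group and deliver oxygen to its E-methyl, so that the new CH2OH stands trans to the chain.

**Step 3**
Reactants: 3 (2E,6E)-2,6-dimethyl-9-(2-methyl-1,3-dioxolan-2-yl)nona-2,6-dien-1-ol
Product: 4 2-[(3E,7E)-9-bromo-4,8-dimethylnona-3,7-dien-1-yl]-2-methyl-1,3-dioxolane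
Conditions: CBr4 (1.2 equiv), PPh3 (1.25 equiv), CH2Cl2, −20 to 0 °C; used without storage
Reagents that add atoms: carbon tetrabromide, BrC(Br)(Br)Br
Why: The Appel reaction replaces the primary allylic hydroxyl by bromide through an alkoxyphosphonium salt under neutral conditions that spare the dioxolane and leave the E olefin in place.

**Step 4**
Reactants: 5 (1R,2S,5R)-8-phenylmenthol; 6 methyl 2-methylacetoacetate
Product: 7 (1R,2S,5R)-8-phenylmenthyl 2-methyl-3-oxobutanoate (C2 epimers)
Conditions: DMAP (0.3 equiv), toluene, reflux, MeOH removed over 4 Å molecular sieves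
Reagents that add atoms: none
Why: DMAP-catalysed transesterification of a β-keto ester runs through an acylketene-type intermediate and therefore acylates even this hindered secondary alcohol, the C2 centre of 7 being an epimer mixture of no consequence.

**Step 5**
Reactants: 7 (1R,2S,5R)-8-phenylmenthyl 2-methyl-3-oxobutanoate; 4 2-[(3E,7E)-9-bromo-4,8-dimethylnona-3,7-dien-1-yl]-2-methyl-1,3-dioxolane
Product: 9 (1R,2S,5R)-8-phenylmenthyl (6E,10E)-2,6,10-trimethyl-13-(2-methyl-1,3-dioxolan-2-yl)-3-oxotrideca-6,10-dienoate, via sodium lithium dienolate 8 (not isolated)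
Conditions: NaH (1.1 equiv), THF, 0 °C; n-BuLi (1.05 equiv), 0 °C; then 4, 0 °C to rt; aq. NH4Cl
Reagents that add atoms: none
Why: In the Huckin–Weiler dianion alkylation the more basic terminal carbanion of the dienolate displaces the allylic bromide in an SN2 reaction, which forms C1–C2 without touching the α-carbon or the two E olefins.

**Step 6**
Reactants: 9 (1R,2S,5R)-8-phenylmenthyl (6E,10E)-2,6,10-trimethyl-13-(2-methyl-1,3-dioxolan-2-yl)-3-oxotrideca-6,10-dienoate
Product: 10 (1R,2S,5R)-8-phenylmenthyl 13,13-ethylenedioxy-3-oxo-14,15-dinorlabd-8(17)-en-19-oate, (4R,5R,9S,10R), ester axial and cis to C20, H5 and H9 α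
Conditions: Mn(OAc)3·2H2O (2.2 equiv), Cu(OAc)2·H2O (1.0 equiv), degassed EtOH, 25 to 40 °C; minor C4 diastereomer removed by chromatography
Reagents that add atoms: none
Why: Mn(OAc)3 (trivalent manganese) oxidises the enolised α-methyl β-keto ester to the electrophilic tertiary C4 radical, which adds to C5 of the E C5=C10 olefin; the tertiary C10 radical so formed adds to C9 of the E C8=C9 olefin, and Cu(OAc)2 (divalent copper) converts the resulting tertiary C8 radical into an alkylcopper species that loses a β-hydrogen, mainly from C17. The closest known reaction type is the oxidative free-radical polyene cyclisation of 2-alkyl-3-oxo esters with Mn(OAc)3 and Cu(OAc)2, which is also known for 8-phenylmenthyl esters. Ring A (C4–C5) and ring B (C9–C10) each close 6-endo-trig, the attack going to the CH end of each trisubstituted olefin so that a tertiary radical results both times. The chair–chair folding of the E,E-diene sets the trans C5–H/C10–CH3 fusion and the equatorial C9 chain, the ester at C4 ends axial and cis to C20 because the radical reacts with its C3=O turned away from the ester, and the absolute sense comes from the aryl ring of the auxiliary covering the Si face of C4 so that C5 bonds to the Re face. The step needs face selectivity at C4 (auxiliary), 6-endo regioselectivity (substitution pattern of the olefins) and a stop after two rings (C13 is a ketal carbon, not an olefin), and ethanol in place of acetic acid should keep the dioxolane intact. Olefin isomers at C7 or C8=C9 from the copper-mediated elimination are carried along, because step 13 funnels all of them into the C8=C9 isomer.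

**Step 7**
Reactants: 10 (1R,2S,5R)-8-phenylmenthyl 13,13-ethylenedioxy-3-oxo-14,15-dinorlabd-8(17)-en-19-oate
Product: 11 (1R,2S,5R)-8-phenylmenthyl 13,13-ethylenedioxy-3β-hydroxy-14,15-dinorlabd-8(17)-en-19-oate
Conditions: NaBH4, EtOH, 0 °C
Reagents that add atoms: none
Why: Borohydride reduction is chemoselective for the C3 ketone over the hindered ester and the ketal and should deliver hydride to the α face, away from the axial C19 ester and C20 methyl, to give the equatorial 3β-alcohol, whose configuration does not matter because C3 is deoxygenated in step 9.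

**Step 8**
Reactants: 11 (1R,2S,5R)-8-phenylmenthyl 13,13-ethylenedioxy-3β-hydroxy-14,15-dinorlabd-8(17)-en-19-oate
Product: 12 (1R,2S,5R)-8-phenylmenthyl 13,13-ethylenedioxy-3β-(imidazol-1-ylthiocarbonyloxy)-14,15-dinorlabd-8(17)-en-19-oate
Conditions: 1,1'-thiocarbonyldiimidazole (3 equiv), DMAP (0.2 equiv), ClCH2CH2Cl, 80 °C
Reagents that add atoms: 1,1'-thiocarbonyldiimidazole, S=C(n1ccnc1)n1ccnc1
Why: Acyl transfer from thiocarbonyldiimidazole gives the thiocarbonyl derivative needed for radical deoxygenation under neutral conditions, which avoids the retro-aldol opening that an alkoxide of this β-hydroxy ester could undergo.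

**Step 9**
Reactants: 12 (1R,2S,5R)-8-phenylmenthyl 13,13-ethylenedioxy-3β-(imidazol-1-ylthiocarbonyloxy)-14,15-dinorlabd-8(17)-en-19-oate
Product: 13 (1R,2S,5R)-8-phenylmenthyl 13,13-ethylenedioxy-14,15-dinorlabd-8(17)-en-19-oate
Conditions: Bu3SnH (2 equiv), AIBN (0.2 equiv), toluene, 110 °C
Reagents that add atoms: none
Why: In the Barton–McCombie deoxygenation the stannyl radical adds to sulfur, the C3–O bond fragments and the secondary C3 radical, which has no olefin within reach, takes hydrogen from the stannane.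

**Step 10**
Reactants: 13 (1R,2S,5R)-8-phenylmenthyl 13,13-ethylenedioxy-14,15-dinorlabd-8(17)-en-19-oate
Product: 15 19-hydroxy-14,15-dinorlabd-8(17)-en-13-one, via ketal alcohol 14 (not isolated)
Conditions: LiAlH4 (4 equiv), THF, reflux; then 2 M HCl, THF, rt; 8-phenylmenthol recovered
Reagents that add atoms: water, O
Why: LiAlH4 reduction cleaves the hindered auxiliary ester reductively to the C19 primary alcohol and returns 8-phenylmenthol, and the dilute aqueous acid of the work-up hydrolyses the dioxolane at a temperature at which the 8(17) olefin should not move.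

**Step 11**
Reactants: 15 19-hydroxy-14,15-dinorlabd-8(17)-en-13-one
Product: 17 13-oxo-14,15-dinorlabd-8(17)-en-19-oic acid, via aldehyde 16 (not isolated)
Conditions: CrO3, H2SO4, H2O, acetone, 0 °C
Reagents that add atoms: water, O
Why: The Jones oxidation takes the neopentyl primary alcohol through the aldehyde hydrate to the carboxylic acid, the ketone and the 1,1-disubstituted olefin being inert to chromic acid at 0 °C.

**Step 12**
Reactants: 17 13-oxo-14,15-dinorlabd-8(17)-en-19-oic acid
Product: 18 methyl 13-oxo-14,15-dinorlabd-8(17)-en-19-oate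
Conditions: MeI (3 equiv), K2CO3 (2 equiv), DMF, rt
Reagents that add atoms: iodomethane, CI
Why: O-Alkylation of the carboxylate (SN2 at methyl) esterifies an axial acid that is too hindered for addition–elimination at its carbonyl, and carbonate is too weak a base to alkylate the methyl ketone.

**Step 13**
Reactants: 18 methyl 13-oxo-14,15-dinorlabd-8(17)-en-19-oate
Product: 19 methyl 13-oxo-14,15-dinorlabd-8-en-19-oate
Conditions: HI (57% aq., 0.2 equiv), benzene, 80 °C
Reagents that add atoms: none
Why: Acid-catalysed olefin isomerisation through the tertiary C8 cation should equilibrate the 8(17) olefin, and the C7 isomer carried from step 6, to the tetrasubstituted C8=C9 olefin as the thermodynamic product, which removes the C9 stereocentre and leaves C4, C5 and C10 untouched.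

**Step 14**
Reactants: 19 methyl 13-oxo-14,15-dinorlabd-8-en-19-oate
Product: 20 15-ethyl 19-methyl (13E)-labda-8,13-diene-15,19-dioate
Conditions: (EtO)2P(O)CH2CO2Et (3 equiv), NaH (2.8 equiv), THF, 0 °C to reflux; E isomer separated by chromatography
Reagents that add atoms: triethyl phosphonoacetate, CCOC(=O)CP(=O)(OCC)OCC
Why: The Horner–Wadsworth–Emmons olefination of the methyl ketone is reversible up to the oxaphosphetane and should favour the E enoate with the ester trans to the C12 chain, while the C19 ester has no α-hydrogen and is too hindered to react.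

**Step 15**
Reactants: 20 15-ethyl 19-methyl (13E)-labda-8,13-diene-15,19-dioate
Product: 21 methyl (13E)-15-hydroxylabda-8,13-dien-19-oate
Conditions: i-Bu2AlH (2.2 equiv), CH2Cl2, −78 °C; aq. potassium sodium tartrate
Reagents that add atoms: none
Why: i-Bu2AlH reduces the unhindered conjugated ethyl ester by 1,2-addition to the allylic alcohol much faster than it attacks the axial neopentyl C19 methyl ester, and the E geometry is kept.

**Step 16**
Reactants: 21 methyl (13E)-15-hydroxylabda-8,13-dien-19-oate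
Product: 22 methyl (13E)-15-acetoxylabda-8,13-dien-19-oate (target)
Conditions: Ac2O, pyridine, DMAP (cat.), CH2Cl2, 0 °C to rt
Reagents that add atoms: acetic anhydride, CC(=O)OC(C)=O
Why: DMAP-catalysed acylation of the primary allylic alcohol gives the acetate without touching any stereocentre or either olefin.

**Compound list**

1 | (E)-geranylacetone, (5E)-6,10-dimethylundeca-5,9-dien-2-one, E-pure commercial grade | CC(=O)CC/C=C(\C)CCC=C(C)C | starting material
2 | 2-[(3E)-4,8-dimethylnona-3,7-dien-1-yl]-2-methyl-1,3-dioxolane | CC1(CC/C=C(\C)CCC=C(C)C)OCCO1 | intermediate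
3 | (2E,6E)-2,6-dimethyl-9-(2-methyl-1,3-dioxolan-2-yl)nona-2,6-dien-1-ol | CC1(CC/C=C(\C)CC/C=C(\C)CO)OCCO1 | intermediate
4 | 2-[(3E,7E)-9-bromo-4,8-dimethylnona-3,7-dien-1-yl]-2-methyl-1,3-dioxolane | CC1(CC/C=C(\C)CC/C=C(\C)CBr)OCCO1 | intermediate
5 | (1R,2S,5R)-8-phenylmenthol | C[C@@H]1CC[C@H]([C@@H](C1)O)C(C)(C)c1ccccc1 | starting material
6 | methyl 2-methylacetoacetate (methyl 2-methyl-3-oxobutanoate) | COC(=O)C(C)C(C)=O | starting material
7 | (1R,2S,5R)-8-phenylmenthyl 2-methyl-3-oxobutanoate (C2 epimers) | C[C@@H]1CC[C@H]([C@@H](C1)OC(=O)C(C)C(C)=O)C(C)(C)c1ccccc1 | intermediate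
8 | sodium lithium dienolate (dianion) of 7 | C[C@@H]1CC[C@H]([C@@H](C1)OC(=O)C(C)=C([O-])[CH2-])C(C)(C)c1ccccc1.[Na+].[Li+] | intermediate (not isolated)
9 | (1R,2S,5R)-8-phenylmenthyl (6E,10E)-2,6,10-trimethyl-13-(2-methyl-1,3-dioxolan-2-yl)-3-oxotrideca-6,10-dienoate (C2 epimers) | C[C@@H]1CC[C@H]([C@@H](C1)OC(=O)C(C)C(=O)CC/C(C)=C/CC/C(C)=C/CCC2(C)OCCO2)C(C)(C)c1ccccc1 | intermediate
10 | (1R,2S,5R)-8-phenylmenthyl 13,13-ethylenedioxy-3-oxo-14,15-dinorlabd-8(17)-en-19-oate, (4R,5R,9S,10R) | C[C@@H]1CC[C@H]([C@@H](C1)OC(=O)[C@@]2(C)C(=O)CC[C@]3(C)[C@@H](CCC4(C)OCCO4)C(=C)CC[C@@H]23)C(C)(C)c1ccccc1 | intermediate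
11 | (1R,2S,5R)-8-phenylmenthyl 13,13-ethylenedioxy-3β-hydroxy-14,15-dinorlabd-8(17)-en-19-oate | C[C@@H]1CC[C@H]([C@@H](C1)OC(=O)[C@@]2(C)[C@@H](O)CC[C@]3(C)[C@@H](CCC4(C)OCCO4)C(=C)CC[C@@H]23)C(C)(C)c1ccccc1 | intermediate
12 | (1R,2S,5R)-8-phenylmenthyl 13,13-ethylenedioxy-3β-(imidazol-1-ylthiocarbonyloxy)-14,15-dinorlabd-8(17)-en-19-oate | C[C@@H]1CC[C@H]([C@@H](C1)OC(=O)[C@@]2(C)[C@@H](OC(=S)n5ccnc5)CC[C@]3(C)[C@@H](CCC4(C)OCCO4)C(=C)CC[C@@H]23)C(C)(C)c1ccccc1 | intermediate
13 | (1R,2S,5R)-8-phenylmenthyl 13,13-ethylenedioxy-14,15-dinorlabd-8(17)-en-19-oate | C[C@@H]1CC[C@H]([C@@H](C1)OC(=O)[C@@]2(C)CCC[C@]3(C)[C@@H](CCC4(C)OCCO4)C(=C)CC[C@@H]23)C(C)(C)c1ccccc1 | intermediate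
14 | 13,13-ethylenedioxy-14,15-dinorlabd-8(17)-en-19-ol | OC[C@@]1(C)CCC[C@]2(C)[C@@H](CCC3(C)OCCO3)C(=C)CC[C@@H]12 | intermediate (not isolated)
15 | 19-hydroxy-14,15-dinorlabd-8(17)-en-13-one | OC[C@@]1(C)CCC[C@]2(C)[C@@H](CCC(C)=O)C(=C)CC[C@@H]12 | intermediate
16 | 13-oxo-14,15-dinorlabd-8(17)-en-19-al | O=C[C@@]1(C)CCC[C@]2(C)[C@@H](CCC(C)=O)C(=C)CC[C@@H]12 | intermediate (not isolated)
17 | 13-oxo-14,15-dinorlabd-8(17)-en-19-oic acid | OC(=O)[C@@]1(C)CCC[C@]2(C)[C@@H](CCC(C)=O)C(=C)CC[C@@H]12 | intermediate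
18 | methyl 13-oxo-14,15-dinorlabd-8(17)-en-19-oate | COC(=O)[C@@]1(C)CCC[C@]2(C)[C@@H](CCC(C)=O)C(=C)CC[C@@H]12 | intermediate
19 | methyl 13-oxo-14,15-dinorlabd-8-en-19-oate | COC(=O)[C@@]1(C)CCC[C@]2(C)C(CCC(C)=O)=C(C)CC[C@@H]12 | intermediate
20 | 15-ethyl 19-methyl (13E)-labda-8,13-diene-15,19-dioate | COC(=O)[C@@]1(C)CCC[C@]2(C)C(CC/C(C)=C/C(=O)OCC)=C(C)CC[C@@H]12 | intermediate
21 | methyl (13E)-15-hydroxylabda-8,13-dien-19-oate | COC(=O)[C@@]1(C)CCC[C@]2(C)C(CC/C(C)=C/CO)=C(C)CC[C@@H]12 | intermediate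
22 | methyl (13E)-15-acetoxylabda-8,13-dien-19-oate, (4S,5R,10S) | COC(=O)[C@@]1(C)CCC[C@]2(C)C(CC/C(C)=C/COC(C)=O)=C(C)CC[C@@H]12 | target

**Step count**

Total: 16 steps. Longest linear sequence: 15 steps (1 to 22 through steps 1–3 and 5–16; step 4 is the side branch).

**Steps most likely to fail**

Step 6. The auxiliary may discriminate the two faces of the C4 radical poorly or in the sense opposite to the one assumed, and the C10 radical may be oxidised before ring B closes. The fallback gives up control by the ester in favour of a resolution. It sets out from bromide 4 and keto ester 6 and returns at 18.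
- Compound 6 is converted (NaH, then n-BuLi) into its dienolate F1, which is alkylated with 4 to the methyl keto ester F2.
- The same Mn(OAc)3/Cu(OAc)2 cascade should give the racemic bicyclic 3-oxo ester F3, with the relative configuration fixed by the chair–chair array.
- NaBH4 gives the racemic 3β-alcohol F4.
- Acylation with (1S)-camphanic chloride (pyridine, DMAP) gives two diastereomeric esters, from which the camphanate of the normal series F5 is separated by chromatography or crystallisation.
- Methanolysis (K2CO3, MeOH) gives the enantiopure 3β-alcohol F6, thiocarbonyldiimidazole gives the imidazolide F7, and Bu3SnH/AIBN gives the deoxygenated ketal methyl ester F8.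
- Hydrolysis of F8 (1 M HCl, THF) joins the route at 18; steps 10–12 are then not needed.

Step 13. The equilibration may stop at a mixture with the C7 olefin, or the C8 cation may be captured by the C13 carbonyl oxygen to give a cyclic enol ether. The fallback builds the tetrasubstituted olefin regiospecifically without a cation. It sets out from 13 and returns at 19.
- Ozonolysis of 13 (O3, CH2Cl2/MeOH, −78 °C; Me2S) gives the C8 ketone F9.
- Tf2O with 2,6-di-tert-butyl-4-methylpyridine should give the more substituted C8=C9 enol triflate F10.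
- Pd(PPh3)4-catalysed Negishi coupling with MeZnCl installs C17 to give the C8=C9 auxiliary ester F11.
- The conditions of steps 10–12 applied to F11 lead through the ketal alcohol F12, the keto alcohol F13, the aldehyde F14 and the keto acid F15, whose methylation gives 19.

Step 14. The olefination of a methyl ketone may show low E/Z selectivity, so that material is lost late as the Z isomer. The fallback sets the 13E geometry by syn-carbometalation. It sets out from 19 and returns at 21.
- Kinetic enolisation of the methyl ketone (LiN(i-Pr)2, THF, −78 °C) and trapping with ClP(O)(OEt)2 gives the enol phosphate F16.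
- Elimination with more LiN(i-Pr)2 gives the terminal alkyne F17.
- Methylalumination with AlMe3 and Cp2ZrCl2 (cat.) gives the (E)-alkenylalane F18 by syn addition.
- Paraformaldehyde converts F18 directly into 21; step 15 is then skipped.

**Further compounds**

F1 | step 6 | sodium lithium dienolate of methyl 2-methylacetoacetate | COC(=O)C(C)=C([O-])[CH2-].[Na+].[Li+]
F2 | step 6 | methyl (6E,10E)-2,6,10-trimethyl-13-(2-methyl-1,3-dioxolan-2-yl)-3-oxotrideca-6,10-dienoate | COC(=O)C(C)C(=O)CC/C(C)=C/CC/C(C)=C/CCC1(C)OCCO1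
F3 | step 6 | rac-methyl 13,13-ethylenedioxy-3-oxo-14,15-dinorlabd-8(17)-en-19-oate (both enantiomers) | COC(=O)[C@@]1(C)C(=O)CC[C@]2(C)[C@@H](CCC3(C)OCCO3)C(=C)CC[C@@H]12.COC(=O)[C@]1(C)C(=O)CC[C@@]2(C)[C@H](CCC3(C)OCCO3)C(=C)CC[C@H]12
F4 | step 6 | rac-methyl 13,13-ethylenedioxy-3β-hydroxy-14,15-dinorlabd-8(17)-en-19-oate (both enantiomers) | COC(=O)[C@@]1(C)[C@@H](O)CC[C@]2(C)[C@@H](CCC3(C)OCCO3)C(=C)CC[C@@H]12.COC(=O)[C@]1(C)[C@H](O)CC[C@@]2(C)[C@H](CCC3(C)OCCO3)C(=C)CC[C@H]12
F5 | step 6 | methyl 3β-[(1S,4R)-camphanoyloxy]-13,13-ethylenedioxy-14,15-dinorlabd-8(17)-en-19-oate, normal series | COC(=O)[C@@]1(C)[C@@H](OC(=O)[C@@]45CC[C@@](C)(C(=O)O4)C5(C)C)CC[C@]2(C)[C@@H](CCC3(C)OCCO3)C(=C)CC[C@@H]12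
F6 | step 6 | methyl 13,13-ethylenedioxy-3β-hydroxy-14,15-dinorlabd-8(17)-en-19-oate, single enantiomer | COC(=O)[C@@]1(C)[C@@H](O)CC[C@]2(C)[C@@H](CCC3(C)OCCO3)C(=C)CC[C@@H]12
F7 | step 6 | methyl 13,13-ethylenedioxy-3β-(imidazol-1-ylthiocarbonyloxy)-14,15-dinorlabd-8(17)-en-19-oate | COC(=O)[C@@]1(C)[C@@H](OC(=S)n4ccnc4)CC[C@]2(C)[C@@H](CCC3(C)OCCO3)C(=C)CC[C@@H]12
F8 | step 6 | methyl 13,13-ethylenedioxy-14,15-dinorlabd-8(17)-en-19-oate | COC(=O)[C@@]1(C)CCC[C@]2(C)[C@@H](CCC3(C)OCCO3)C(=C)CC[C@@H]12
F9 | step 13 | (1R,2S,5R)-8-phenylmenthyl 13,13-ethylenedioxy-8-oxo-14,15,17-trinorlabdan-19-oate | C[C@@H]1CC[C@H]([C@@H](C1)OC(=O)[C@@]2(C)CCC[C@]3(C)[C@@H](CCC4(C)OCCO4)C(=O)CC[C@@H]23)C(C)(C)c1ccccc1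
F10 | step 13 | (1R,2S,5R)-8-phenylmenthyl 13,13-ethylenedioxy-8-(trifluoromethylsulfonyloxy)-14,15,17-trinorlabd-8-en-19-oate | C[C@@H]1CC[C@H]([C@@H](C1)OC(=O)[C@@]2(C)CCC[C@]3(C)C(CCC4(C)OCCO4)=C(OS(=O)(=O)C(F)(F)F)CC[C@@H]23)C(C)(C)c1ccccc1
F11 | step 13 | (1R,2S,5R)-8-phenylmenthyl 13,13-ethylenedioxy-14,15-dinorlabd-8-en-19-oate | C[C@@H]1CC[C@H]([C@@H](C1)OC(=O)[C@@]2(C)CCC[C@]3(C)C(CCC4(C)OCCO4)=C(C)CC[C@@H]23)C(C)(C)c1ccccc1
F12 | step 13 | 13,13-ethylenedioxy-14,15-dinorlabd-8-en-19-ol | OC[C@@]1(C)CCC[C@]2(C)C(CCC3(C)OCCO3)=C(C)CC[C@@H]12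
F13 | step 13 | 19-hydroxy-14,15-dinorlabd-8-en-13-one | OC[C@@]1(C)CCC[C@]2(C)C(CCC(C)=O)=C(C)CC[C@@H]12
F14 | step 13 | 13-oxo-14,15-dinorlabd-8-en-19-al | O=C[C@@]1(C)CCC[C@]2(C)C(CCC(C)=O)=C(C)CC[C@@H]12
F15 | step 13 | 13-oxo-14,15-dinorlabd-8-en-19-oic acid | OC(=O)[C@@]1(C)CCC[C@]2(C)C(CCC(C)=O)=C(C)CC[C@@H]12
F16 | step 14 | methyl 13-(diethoxyphosphoryloxy)-14,15-dinorlabda-8,13(16)-dien-19-oate | COC(=O)[C@@]1(C)CCC[C@]2(C)C(CCC(=C)OP(=O)(OCC)OCC)=C(C)CC[C@@H]12
F17 | step 14 | methyl 15,16-dinorlabd-8-en-13-yn-19-oate | COC(=O)[C@@]1(C)CCC[C@]2(C)C(CCC#C)=C(C)CC[C@@H]12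
F18 | step 14 | methyl (13E)-14-(dimethylalumanyl)-15-norlabda-8,13-dien-19-oate | COC(=O)[C@@]1(C)CCC[C@]2(C)C(CC/C(C)=C/[Al](C)C)=C(C)CC[C@@H]12
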